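## Retrosynthetic overview
1. Target ⇒ epimerisation at C4 plus aryl–C(=O) disconnection. This gives an endo-aryl furofuranone (oxolane ring A fused to lactone ring B) and 3,4,5-trimethoxyphenyllithium. Opening ring B releases the CH2OH and the aroyl group together.
2. Furofuranone ⇒ O1–C5 disconnection (key step). The free benzylic alcohol closes by intramolecular oxa-Michael addition onto an α-methylene-γ-butyrolactone.
3. α-Methylene lactone ⇒ C4=C5 disconnection. This is a Mannich methylenation of the β-(α-hydroxybenzyl)butyrolactone.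
4. Hydroxy lactone ⇒ C2–C3 disconnection. An L-proline anti-aldol of methyl 4-oxobutanoate with veratraldehyde, then reduction and lactonisation, sets C2 and C3.
5. Ring order: ring B (temporary lactone, masks the primary OH) is formed first, ring A (oxolane) second, and ring B is opened last.

Assumption: the locants O1, C2 (aryl), C3 (CH2OH), C4 (aroyl) and C5 (CH2) of the target oxolane are used for the same atoms in all precursors. The SMILES is read as 2R,3R,4S, that is 2,3-cis and 3,4-trans.

## Route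

Step 1
Reactants: 1 3,4-dimethoxybenzaldehyde (veratraldehyde); 2 methyl 4-oxobutanoate
Product: 5 (4R)-4-[(R)-(3,4-dimethoxyphenyl)(hydroxy)methyl]oxolan-2-one, via anti-aldol aldehyde 3 (not isolated), via diol ester 4 (not isolated)
Conditions: (S)-pyrrolidine-2-carboxylic acid (L-proline, 20 mol %), DMF, 4 °C, 2 added over 24 h to 1 (1.5 equiv); then MeOH, NaBH4, −20 → 0 °C; aq NH4Cl
Reagents that add atoms: none
Why: Enamine-catalysed direct cross-aldol (Houk–List chair transition state): the E-enamine of 2 attacks the Re face of 1, which sets C2 (R) and the anti-related C3 (R after reduction) in one event, and immediate NaBH4 reduction prevents epimerisation while the new primary alkoxide lactonises onto the methyl ester, so that only the benzylic OH stays free.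

Step 2
Reactants: 5 (4R)-4-[(R)-(3,4-dimethoxyphenyl)(hydroxy)methyl]oxolan-2-one
Product: 8 (4R)-4-[(R)-(3,4-dimethoxyphenyl)(hydroxy)methyl]-3-methylideneoxolan-2-one, via Mannich base 6 (not isolated), via methiodide salt 7 (not isolated)
Conditions: LiN(i-Pr)2 (2.2 equiv), THF, −78 °C; CH2=NMe2+ I− (1.5 equiv), −78 °C → rt; H2O; crude 6, MeI, MeOH, rt; then aq NaHCO3/CH2Cl2, rt
Reagents that add atoms: N,N-dimethylmethyleneiminium iodide (Eschenmoser's salt), C=[N+](C)C.[I-]; iodomethane, CI (its methyl group is carried only by 7 and leaves again)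
Why: Enolate Mannich reaction, exhaustive methylation and E1cB (Hofmann-type) elimination form the standard α-methylenation of γ-butyrolactones; the second equivalent of base carries the OH as its alkoxide, C2 and C3 are not touched, and the transient α-centre of 6 and 7 is destroyed again.

Step 3
Reactants: 8 (4R)-4-[(R)-(3,4-dimethoxyphenyl)(hydroxy)methyl]-3-methylideneoxolan-2-one
Product: 9 (3aR,4R,6aR)-4-(3,4-dimethoxyphenyl)tetrahydro-1H,3H-furo[3,4-c]furan-1-one (aryl endo)
Conditions: EtN=P(NMe2)2–N=P(NMe2)3 (phosphazene base P2-Et, 5 mol %), t-BuOH (2 equiv, proton shuttle), toluene (0.01 M), −40 → 0 °C; AcOH quench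
Reagents that add atoms: none
Why: Proposed new method: a phosphazene-catalysed 5-endo-trig oxa-Michael cycloisomerisation of a β-(α-hydroxybenzyl)-α-methylene-γ-butyrolactone, forming the O1–C5 bond and ring A; the non-nucleophilic superbase turns the benzylic OH into a loosely paired alkoxide, the s-cis-locked and terminally unsubstituted exocyclic enoate is electrophilic enough and the cis-bicyclo[3.3.0]octane product unstrained enough to override the usual reluctance of oxygen nucleophiles towards 5-endo-trig closure, acyl migration is a poor competitor because it needs a strained 2,6-dioxabicyclo[2.2.1]heptane tetrahedral intermediate, the benzylic C–O bond is never broken so C2 and C3 are retained (aryl ends up endo), and protonation of the lactone enolate can only give the cis ring fusion (C4 provisionally R); the closest known reaction types are phosphazene- or phosphine-catalysed intermolecular oxa-Michael additions of alcohols to acrylates and alkoxide-induced 5-endo-trig closures of γ-hydroxy vinyl sulfones.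

Step 4
Reactants: 9 (3aR,4R,6aR)-4-(3,4-dimethoxyphenyl)tetrahydro-1H,3H-furo[3,4-c]furan-1-one; 10 5-bromo-1,2,3-trimethoxybenzene
Product: 14 (2R,3R,4S)-2-(3,4-dimethoxyphenyl)-3-(hydroxymethyl)-4-(3,4,5-trimethoxybenzoyl)oxolane (target), via aryllithium 11 (not isolated), via bicyclic hemiketal 12 (not isolated), via all-cis hydroxy ketone 13 (not isolated)
Conditions: 10 (1.1 equiv), n-BuLi (1.1 equiv), THF, −78 °C; added to 9, THF, −78 °C, 1 h; AcOH (1.2 equiv), → rt; then 1,8-diazabicyclo[5.4.0]undec-7-ene (DBU, 0.5 equiv), rt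
Reagents that add atoms: none
Why: 1,2-Addition of an aryllithium to a γ-lactone stops at the cyclic lithium hemiketal at −78 °C and opens on quenching to the hydroxy ketone, and thermodynamic epimerisation α to the aryl ketone then moves the aroyl group off the crowded all-cis face to the 3,4-trans arrangement, which sets C4 (S) while the non-enolisable C2 and C3 stay fixed.

## Compound list
1 | 3,4-dimethoxybenzaldehyde | COc1ccc(C=O)cc1OC | starting material
2 | methyl 4-oxobutanoate | COC(=O)CCC=O | starting material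
3 | methyl (3S,4R)-4-(3,4-dimethoxyphenyl)-3-formyl-4-hydroxybutanoate | COc1ccc([C@H](O)[C@@H](C=O)CC(=O)OC)cc1OC | intermediate
4 | methyl (3R,4R)-4-(3,4-dimethoxyphenyl)-4-hydroxy-3-(hydroxymethyl)butanoate | COc1ccc([C@H](O)[C@@H](CO)CC(=O)OC)cc1OC | intermediate
5 | (4R)-4-[(R)-(3,4-dimethoxyphenyl)(hydroxy)methyl]oxolan-2-one | COc1ccc([C@H](O)[C@H]2COC(=O)C2)cc1OC | intermediate
6 | (3S,4R)-4-[(R)-(3,4-dimethoxyphenyl)(hydroxy)methyl]-3-[(dimethylamino)methyl]oxolan-2-one (3,4-trans) | COc1ccc([C@H](O)[C@H]2COC(=O)[C@@H]2CN(C)C)cc1OC | intermediate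
7 | {(3S,4R)-4-[(R)-(3,4-dimethoxyphenyl)(hydroxy)methyl]-2-oxooxolan-3-yl}-N,N,N-trimethylmethanaminium iodide | COc1ccc([C@H](O)[C@H]2COC(=O)[C@@H]2C[N+](C)(C)C)cc1OC.[I-] | intermediate
8 | (4R)-4-[(R)-(3,4-dimethoxyphenyl)(hydroxy)methyl]-3-methylideneoxolan-2-one | COc1ccc([C@H](O)[C@H]2COC(=O)C2=C)cc1OC | intermediate
9 | (3aR,4R,6aR)-4-(3,4-dimethoxyphenyl)tetrahydro-1H,3H-furo[3,4-c]furan-1-one | COc1ccc([C@@H]2OC[C@@H]3C(=O)OC[C@H]23)cc1OC | intermediate
10 | 5-bromo-1,2,3-trimethoxybenzene | COc1cc(Br)cc(OC)c1OC | starting material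
11 | (3,4,5-trimethoxyphenyl)lithium | [Li]c1cc(OC)c(OC)c(OC)c1 | intermediate
12 | (3aR,4R,6aR)-4-(3,4-dimethoxyphenyl)-1-(3,4,5-trimethoxyphenyl)tetrahydro-1H,3H-furo[3,4-c]furan-1-ol (both C-1 anomers) | COc1ccc([C@@H]2OC[C@@H]3C(O)(c4cc(OC)c(OC)c(OC)c4)OC[C@H]23)cc1OC | intermediate
13 | (2R,3R,4R)-2-(3,4-dimethoxyphenyl)-3-(hydroxymethyl)-4-(3,4,5-trimethoxybenzoyl)oxolane (all-cis) | COc1ccc([C@@H]2OC[C@H](C(=O)c3cc(OC)c(OC)c(OC)c3)[C@@H]2CO)cc1OC | intermediate
14 | (2R,3R,4S)-2-(3,4-dimethoxyphenyl)-3-(hydroxymethyl)-4-(3,4,5-trimethoxybenzoyl)oxolane | COc1ccc([C@@H]2OC[C@@H](C(=O)c3cc(OC)c(OC)c(OC)c3)[C@@H]2CO)cc1OC | target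

## Step count and risks
Total step count: 4. Longest linear sequence: 4 (1 or 2 → 5 → 8 → 9 → 14; 10 enters in step 4).

**Step 3 (the new reaction).**
- It may fail for four reasons:
  - the 5-endo-trig geometry is unfavourable, and the aryl group has to go endo;
  - the base may isomerise the exocyclic alkene into the butenolide, which would destroy C3;
  - the base may start vinyl-addition oligomerisation;
  - acyl migration may lead to the regioisomeric bicycle.
- The fallback uses known chemistry only. It sets out from 5 and comes back at 9.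
- Claisen formylation of 5 (NaH, HCO2Et, THF) gives (4R)-4-[(R)-(3,4-dimethoxyphenyl)(hydroxy)methyl]-3-(hydroxymethylidene)oxolan-2-one F4.
- Pyridinium p-toluenesulfonate and molecular sieves in CH2Cl2 close the benzylic OH onto the formyl carbon. This is a favoured 5-exo-trig hemiacetalisation followed by loss of water. It gives the bicyclic enol ether (3aR,4R)-4-(3,4-dimethoxyphenyl)-3a,4-dihydro-1H,3H-furo[3,4-c]furan-1-one F5.
- Hydrogenation of F5 over 5 % Rh/Al2O3 (H2, 1 atm, EtOAc) takes place on the face opposite to the aryl group and gives cis-fused 9.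

**Step 1.**
- The electron-rich aldehyde 1 is a sluggish acceptor. Self-aldolisation of 2 and a modest anti:syn ratio can therefore depress the yield.
- The fallback replaces organocatalysis by auxiliary control. It sets out from 1 and comes back at 5.
- Commercial (4R)-4-benzyl-1,3-oxazolidin-2-one is N-acylated (n-BuLi, methyl 4-chloro-4-oxobutanoate) to (4R)-4-benzyl-3-(4-methoxy-4-oxobutanoyl)-1,3-oxazolidin-2-one F1.
- The MgCl2-catalysed anti-aldol of F1 with 1 (MgCl2 10 mol %, Et3N, Me3SiCl, EtOAc, rt) proceeds through the chelated magnesium Z-enolate, attacked opposite to the benzyl group. It gives methyl (3S)-4-[(4R)-4-benzyl-2-oxo-1,3-oxazolidin-3-yl]-3-{(R)-(3,4-dimethoxyphenyl)[(trimethylsilyl)oxy]methyl}-4-oxobutanoate F2.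
- LiBH4/MeOH (THF, 0 °C) removes the auxiliary reductively. The primary alkoxide then closes onto the methyl ester to give (4R)-4-{(R)-(3,4-dimethoxyphenyl)[(trimethylsilyl)oxy]methyl}oxolan-2-one F3.
- Dilute citric acid cleaves the silyl ether of F3 to 5.

**Step 4.**
- Enolisation of 9 by the basic aryllithium or double addition can erode the yield.
- Prolonged base treatment could trigger retro-oxa-Michael opening of the β-alkoxy ketone.
- The fallback changes the oxidation-state logic. It sets out from 9 and comes back at 13.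
- i-Bu2AlH (toluene, −78 °C) reduces 9 to the lactol (3aR,4R,6aR)-4-(3,4-dimethoxyphenyl)tetrahydro-1H,3H-furo[3,4-c]furan-1-ol F6.
- 11 (2.2 equiv) opens F6 to the diol (2R,3R,4R)-2-(3,4-dimethoxyphenyl)-3-(hydroxymethyl)-4-[hydroxy(3,4,5-trimethoxyphenyl)methyl]oxolane F7, as a mixture of carbinol epimers.
- MnO2 (CH2Cl2, rt) oxidises only the benzylic alcohol of F7 to give 13. This is epimerised to 14 with DBU as in step 4.

## Further compounds
F1 | step 1 | (4R)-4-benzyl-3-(4-methoxy-4-oxobutanoyl)-1,3-oxazolidin-2-one | COC(=O)CCC(=O)N1[C@H](Cc2ccccc2)COC1=O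
F2 | step 1 | methyl (3S)-4-[(4R)-4-benzyl-2-oxo-1,3-oxazolidin-3-yl]-3-{(R)-(3,4-dimethoxyphenyl)[(trimethylsilyl)oxy]methyl}-4-oxobutanoate | COc1ccc([C@H](O[Si](C)(C)C)[C@H](CC(=O)OC)C(=O)N2[C@H](Cc3ccccc3)COC2=O)cc1OC
F3 | step 1 | (4R)-4-{(R)-(3,4-dimethoxyphenyl)[(trimethylsilyl)oxy]methyl}oxolan-2-one | COc1ccc([C@H](O[Si](C)(C)C)[C@H]2COC(=O)C2)cc1OC
F4 | step 3 | (4R)-4-[(R)-(3,4-dimethoxyphenyl)(hydroxy)methyl]-3-(hydroxymethylidene)oxolan-2-one | COc1ccc([C@H](O)[C@H]2COC(=O)C2=CO)cc1OC
F5 | step 3 | (3aR,4R)-4-(3,4-dimethoxyphenyl)-3a,4-dihydro-1H,3H-furo[3,4-c]furan-1-one | COc1ccc([C@@H]2OC=C3C(=O)OC[C@H]23)cc1OC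
F6 | step 4 | (3aR,4R,6aR)-4-(3,4-dimethoxyphenyl)tetrahydro-1H,3H-furo[3,4-c]furan-1-ol (anomers) | COc1ccc([C@@H]2OC[C@@H]3C(O)OC[C@H]23)cc1OC
F7 | step 4 | (2R,3R,4R)-2-(3,4-dimethoxyphenyl)-3-(hydroxymethyl)-4-[hydroxy(3,4,5-trimethoxyphenyl)methyl]oxolane (carbinol epimers) | COc1ccc([C@@H]2OC[C@H](C(O)c3cc(OC)c(OC)c(OC)c3)[C@@H]2CO)cc1OC
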